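**Retrosynthetic overview**
1. Target 34 ⇒ 32 by removing the C15 silyl ether and the C8 crotonate; both are put on after the ring system is complete.
2. Ten-membered carbocycle (formed last) ⇒ diene 31 by ring-closing metathesis across the (Z)-C4=C5 alkene.
3. Key union: the C7–C8 bond of 31 ⇒ furanone aldehyde 29 + (S)-3-(bromomethyl)-5-vinylbutenolide 12 by zinc-mediated Barbier allylation, which also unveils the α-methylene-γ-lactone and sets C7 and C8.
4. 29 ⇒ α-hydroxy ynone 27 (gold-catalysed closure of the 3(2H)-furanone, second ring) ⇒ Weinreb amide 24 + enyne 16; C10 comes from (S)-lactic acid by Seebach alkylation.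
5. 12 ⇒ D-glutamic acid (the γ-lactone is the first ring; C6 from the chiral pool) by Wittig methylenation, α-selenenylation, hydroxymethylation and selenoxide elimination.

Assumption: the SMILES is taken as drawn, i.e. (6S,7S,8R,10R) with a 4Z alkene in germacrane numbering (C1 ketone, C2=C3 in the furanone, C3–O–C10 bridge, C6–O lactone, C8 ester, C13 exocyclic methylene, C14 methyl, C15 CH2OH); this numbering is used in the text. Compounds 7–10 are used as mixtures of epimers at the selenium-bearing carbon, which is destroyed in step 7.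

**Lactone fragment**

Step 1
Reactants: 1 D-glutamic acid
Product: 2 (2R)-5-oxooxolane-2-carboxylic acid
Conditions: NaNO2, aq. HCl, 0 °C → rt
Reagents that add atoms: none
Why: Diazotisation followed by double-inversion substitution (α-lactone, then attack of the side-chain carboxylate) gives the γ-lactone with net retention, so the future C6 keeps the D (R) configuration.

Step 2
Reactants: 2 (2R)-5-oxooxolane-2-carboxylic acid
Product: 3 (5R)-5-(hydroxymethyl)oxolan-2-one
Conditions: BH3·SMe2, THF, 0 °C → rt; MeOH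
Reagents that add atoms: none
Why: Chemoselective borane reduction takes the free carboxylic acid to the primary alcohol much faster than it touches the lactone.

Step 3
Reactants: 3 (5R)-5-(hydroxymethyl)oxolan-2-one
Product: 4 (2R)-5-oxooxolane-2-carbaldehyde
Conditions: Dess–Martin periodinane, CH2Cl2, 0 °C → rt (crude product used at once)
Reagents that add atoms: none
Why: Dess–Martin oxidation stops at the aldehyde under near-neutral conditions that do not epimerise the α-acyloxy stereocentre.

Step 4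
Reactants: 4 (2R)-5-oxooxolane-2-carbaldehyde
Product: 5 (5R)-5-ethenyloxolan-2-one
Conditions: Ph3PCH3Br, KN(SiMe3)2, THF, 0 °C; then 4, −78 → 0 °C
Reagents that add atoms: methyltriphenylphosphonium bromide, C[P+](c1ccccc1)(c1ccccc1)c1ccccc1.[Br-]
Why: Wittig methylenation with the non-stabilised ylide at low temperature converts the aldehyde faster than it enolises and leaves the lactone alone, so C6 is retained.

Step 5
Reactants: 5 (5R)-5-ethenyloxolan-2-one
Product: 7 (5R)-5-ethenyl-3-(phenylselanyl)oxolan-2-one (both C3 epimers), via lithium enolate 6 (not isolated)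
Conditions: LiN(i-Pr)2, THF, −78 °C; PhSeCl, −78 °C
Reagents that add atoms: phenylselenenyl chloride, Cl[Se]c1ccccc1; LiN(i-Pr)2, [Li]N(C(C)C)C(C)C (lithium of enolate 6 only)
Why: Enolate α-selenenylation is much faster at −78 °C than addition of PhSeCl to the vinyl group, and the new C3 centre need not be controlled because it is removed in step 7.

Step 6
Reactants: 7 (5R)-5-ethenyl-3-(phenylselanyl)oxolan-2-one
Product: 9 (5R)-5-ethenyl-3-(hydroxymethyl)-3-(phenylselanyl)oxolan-2-one (both C3 epimers), via lithium enolate 8 (not isolated)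
Conditions: LiN(i-Pr)2, THF, −78 °C; CH2O (gas, from cracked paraformaldehyde), −78 → −40 °C
Reagents that add atoms: formaldehyde, C=O; LiN(i-Pr)2, [Li]N(C(C)C)C(C)C (lithium of enolate 8 only)
Why: The acidic α-seleno position is deprotonated again and the enolate undergoes aldol addition to monomeric formaldehyde, placing the future C13 on the selenium-bearing carbon.

Step 7
Reactants: 9 (5R)-5-ethenyl-3-(hydroxymethyl)-3-(phenylselanyl)oxolan-2-one
Product: 11 (5S)-5-ethenyl-3-(hydroxymethyl)furan-2(5H)-one, via selenoxide 10 (not isolated)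
Conditions: 30% aq. H2O2 (3 equiv), CH2Cl2, 0 °C → rt
Reagents that add atoms: hydrogen peroxide, OO (oxygen of selenoxide 10 only)
Why: Selenoxide syn-elimination goes toward the ring CH2 and away from the carbinol carbon, giving the endocyclic butenolide without touching C6 (whose descriptor changes to S only because the CIP ranking changes).

Step 8
Reactants: 11 (5S)-5-ethenyl-3-(hydroxymethyl)furan-2(5H)-one
Product: 12 (5S)-3-(bromomethyl)-5-ethenylfuran-2(5H)-one
Conditions: CBr4, PPh3, CH2Cl2, 0 °C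
Reagents that add atoms: carbon tetrabromide, BrC(Br)(Br)Br
Why: Appel bromination converts the primary allylic alcohol into the bromide under base-free conditions that spare the acidic, doubly allylic γ-stereocentre.

**Enyne fragment**

Step 9
Reactants: 13 2-bromoprop-2-en-1-ol
Product: 14 [(2-bromoprop-2-en-1-yl)oxy](tert-butyl)diphenylsilane
Conditions: TBDPSCl, imidazole, CH2Cl2, rt
Reagents that add atoms: tert-butyl(chloro)diphenylsilane, CC(C)(C)[Si](Cl)(c1ccccc1)c1ccccc1
Why: Routine silylation of the primary alcohol, with TBDPS chosen because it survives the aqueous acid of step 19 and can be removed last.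

Step 10
Reactants: 14 [(2-bromoprop-2-en-1-yl)oxy](tert-butyl)diphenylsilane
Product: 15 tert-butyl{[2-methylidene-4-(trimethylsilyl)but-3-yn-1-yl]oxy}diphenylsilane
Conditions: HC≡CSiMe3, Pd(PPh3)2Cl2 (3 mol %), CuI (6 mol %), i-Pr2NH, THF, rt → 45 °C
Reagents that add atoms: trimethylsilylacetylene, C#C[Si](C)(C)C
Why: Sonogashira coupling of the vinyl bromide with the terminal alkyne forms the C3–C4 bond of the conjugated enyne.

Step 11
Reactants: 15 tert-butyl{[2-methylidene-4-(trimethylsilyl)but-3-yn-1-yl]oxy}diphenylsilane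
Product: 16 tert-butyl[(2-methylidenebut-3-yn-1-yl)oxy]diphenylsilane
Conditions: K2CO3 (0.2 equiv), MeOH, 0 °C → rt
Reagents that add atoms: none
Why: Base-catalysed methanolysis cleaves the alkynyl C–Si bond selectively and leaves the hindered silyl ether intact.

**Furanone fragment**

Step 12
Reactants: 17 (S)-lactic acid
Product: 18 (2S,5S)-2-tert-butyl-5-methyl-1,3-dioxolan-4-one
Conditions: t-BuCHO, TsOH·H2O (cat.), H2SO4 (cat.), pentane, reflux (Dean–Stark); recrystallisation at −78 °C
Reagents that add atoms: pivalaldehyde, CC(C)(C)C=O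
Why: Acid-catalysed acetalisation gives mainly the cis dioxolanone, purified by crystallisation, so the lactic acid stereocentre is stored in the new acetal centre (Seebach self-regeneration of stereocentres).

Step 13
Reactants: 18 (2S,5S)-2-tert-butyl-5-methyl-1,3-dioxolan-4-one
Product: 20 (2S,5R)-2-tert-butyl-5-methyl-5-(prop-2-en-1-yl)-1,3-dioxolan-4-one, via lithium enolate 19 (not isolated)
Conditions: LiN(i-Pr)2, THF, −78 °C; allyl bromide, −78 → −30 °C
Reagents that add atoms: allyl bromide, C=CCBr; LiN(i-Pr)2, [Li]N(C(C)C)C(C)C (lithium of enolate 19 only)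
Why: Diastereoselective enolate alkylation occurs on the face opposite the tert-butyl group, so the allyl group takes the place of the original hydrogen and the future C10 is set as R.

Step 14
Reactants: 20 (2S,5R)-2-tert-butyl-5-methyl-5-(prop-2-en-1-yl)-1,3-dioxolan-4-one
Product: 22 (2S,5R)-2-tert-butyl-5-(2,2-dimethoxyethyl)-5-methyl-1,3-dioxolan-4-one, via aldehyde 21 (not isolated)
Conditions: O3, CH2Cl2/MeOH, −78 °C; Me2S, −78 °C → rt; then HC(OMe)3, TsOH·H2O (5 mol %), rt
Reagents that add atoms: ozone, [O-][O+]=O (carbonyl oxygen of aldehyde 21 only); trimethyl orthoformate, COC(OC)OC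
Why: Ozonolysis cleaves the only alkene to the C8 aldehyde and acid-catalysed acetalisation masks it as the dimethyl acetal, while the dioxolanone, which needs far harsher acid to open, is untouched.

Step 15
Reactants: 22 (2S,5R)-2-tert-butyl-5-(2,2-dimethoxyethyl)-5-methyl-1,3-dioxolan-4-one
Product: 23 (2R)-2-hydroxy-N,4,4-trimethoxy-N,2-dimethylbutanamide
Conditions: MeNH(OMe)·HCl, i-PrMgCl, THF, −20 → 0 °C
Reagents that add atoms: N,O-dimethylhydroxylamine hydrochloride, CNOC.Cl
Why: Aminolysis of the activated acyl-acetal carbonyl by the magnesium amide, with loss of pivalaldehyde from the hemiacetal alkoxide, gives the Weinreb amide without touching the quaternary centre.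

Step 16
Reactants: 23 (2R)-2-hydroxy-N,4,4-trimethoxy-N,2-dimethylbutanamide
Product: 24 (2R)-N,4,4-trimethoxy-N,2-dimethyl-2-[(trimethylsilyl)oxy]butanamide
Conditions: Me3SiCl, imidazole, DMF, rt
Reagents that add atoms: chlorotrimethylsilane, C[Si](C)(C)Cl
Why: Silylation of the tertiary alcohol avoids an alkoxide next to the amide and keeps the following acetylide addition clean.

Step 17
Reactants: 16 tert-butyl[(2-methylidenebut-3-yn-1-yl)oxy]diphenylsilane and 24 (2R)-N,4,4-trimethoxy-N,2-dimethyl-2-[(trimethylsilyl)oxy]butanamide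
Product: 27 (3R)-8-[(tert-butyldiphenylsilyl)oxy]-3-hydroxy-1,1-dimethoxy-3-methyl-7-methylideneoct-5-yn-4-one, via lithium acetylide 25 (not isolated), via silyl ether ynone 26 (not isolated)
Conditions: 16, n-BuLi, THF, −78 °C; then 24, −78 → 0 °C; inverse quench into cold 0.5 M HCl; then citric acid, MeOH, rt
Reagents that add atoms: n-butyllithium, [Li]CCCC (lithium of acetylide 25 only)
Why: In this Weinreb ketone synthesis the acetylide adds only once because the chelated tetrahedral intermediate survives until the acidic quench, which also traps the released amine before it can add to the ynone, and mild acidic methanolysis then frees the tertiary alcohol while keeping the acetal.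

Step 18
Reactants: 27 (3R)-8-[(tert-butyldiphenylsilyl)oxy]-3-hydroxy-1,1-dimethoxy-3-methyl-7-methylideneoct-5-yn-4-one
Product: 28 (2R)-5-{3-[(tert-butyldiphenylsilyl)oxy]prop-1-en-2-yl}-2-(2,2-dimethoxyethyl)-2-methylfuran-3(2H)-one
Conditions: Ph3PAuCl (5 mol %), AgOTf (5 mol %), toluene, rt
Reagents that add atoms: none
Why: The cationic gold phosphine complex activates the ynone for 5-endo-dig attack of the tertiary hydroxyl on the β-alkyne carbon (gold-catalysed cycloisomerisation), closing the 3(2H)-furanone with C10 unchanged.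

Step 19
Reactants: 28 (2R)-5-{3-[(tert-butyldiphenylsilyl)oxy]prop-1-en-2-yl}-2-(2,2-dimethoxyethyl)-2-methylfuran-3(2H)-one
Product: 29 2-[(2R)-5-{3-[(tert-butyldiphenylsilyl)oxy]prop-1-en-2-yl}-2-methyl-3-oxo-2,3-dihydrofuran-2-yl]acetaldehyde
Conditions: CF3CO2H/H2O (1:1), CHCl3, 0 °C (crude product used at once)
Reagents that add atoms: water, O
Why: Acid-catalysed acetal hydrolysis frees the C8 aldehyde while the furanone and the acid-stable TBDPS ether survive, and the aldehyde is used directly because its β-oxygen is a potential leaving group.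

**Fragment union and endgame**

Step 20
Reactants: 12 (5S)-3-(bromomethyl)-5-ethenylfuran-2(5H)-one and 29 2-[(2R)-5-{3-[(tert-butyldiphenylsilyl)oxy]prop-1-en-2-yl}-2-methyl-3-oxo-2,3-dihydrofuran-2-yl]acetaldehyde
Product: 31 (4S,5S)-4-{(1R)-2-[(2R)-5-{3-[(tert-butyldiphenylsilyl)oxy]prop-1-en-2-yl}-2-methyl-3-oxo-2,3-dihydrofuran-2-yl]-1-hydroxyethyl}-5-ethenyl-3-methylideneoxolan-2-one, via allylzinc bromide 30 (not isolated)
Conditions: Zn dust, THF/sat. aq. NH4Cl (2:1), 0 °C → rt
Reagents that add atoms: zinc, [Zn] (zinc of 30 only)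
Why: In this Barbier carbonyl allylation the allylzinc adds through its γ-carbon in a chair Zimmerman–Traxler transition state, anti to the C6 vinyl group (C7 S, trans lactone) and with the aldehyde substituent equatorial (C8 R, anti to C6), forming the C7–C8 bond and the α-methylene lactone in one step.

Step 21
Reactants: 31 (4S,5S)-4-{(1R)-2-[(2R)-5-{3-[(tert-butyldiphenylsilyl)oxy]prop-1-en-2-yl}-2-methyl-3-oxo-2,3-dihydrofuran-2-yl]-1-hydroxyethyl}-5-ethenyl-3-methylideneoxolan-2-one
Product: 32 (3aS,4R,6R,10Z,11aS)-10-{[(tert-butyldiphenylsilyl)oxy]methyl}-4-hydroxy-6-methyl-3-methylidene-3a,4,5,6-tetrahydro-6,9-epoxycyclodeca[b]furan-2,7(3H,11aH)-dione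
Conditions: second-generation Hoveyda–Grubbs catalyst [RuCl2(H2IMes)(=CH-C6H4-2-O-i-Pr)] (15 mol %, in portions), toluene (1 mM), 80 °C, argon sparge
Reagents that add atoms: none
Why: Ring-closing metathesis starts at the monosubstituted C6 vinyl group and closes onto the 1,1-disubstituted C4 alkene under high dilution, the bridged ten-membered ring allowing only the Z alkene, while the other alkene pairings would need a cyclobutene or a tetrasubstituted eight-membered ring.

Step 22
Reactants: 32 (3aS,4R,6R,10Z,11aS)-10-{[(tert-butyldiphenylsilyl)oxy]methyl}-4-hydroxy-6-methyl-3-methylidene-3a,4,5,6-tetrahydro-6,9-epoxycyclodeca[b]furan-2,7(3H,11aH)-dione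
Product: 33 (3aS,4R,6R,10Z,11aS)-10-{[(tert-butyldiphenylsilyl)oxy]methyl}-6-methyl-3-methylidene-2,7-dioxo-2,3,3a,4,5,6,7,11a-octahydro-6,9-epoxycyclodeca[b]furan-4-yl (2E)-but-2-enoate
Conditions: (E)-crotonic anhydride, DMAP (0.2 equiv), pyridine, CH2Cl2, 0 °C → rt
Reagents that add atoms: (E)-but-2-enoic anhydride, C/C=C/C(=O)OC(=O)/C=C/C
Why: DMAP-catalysed acylation with the anhydride esterifies the only free hydroxyl with retention at C8 and avoids the ketene pathway that deconjugates crotonyl chloride; it is done after step 21 because a crotonate would compete in the metathesis.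

Step 23
Reactants: 33 (3aS,4R,6R,10Z,11aS)-10-{[(tert-butyldiphenylsilyl)oxy]methyl}-6-methyl-3-methylidene-2,7-dioxo-2,3,3a,4,5,6,7,11a-octahydro-6,9-epoxycyclodeca[b]furan-4-yl (2E)-but-2-enoate
Product: 34 (3aS,4R,6R,10Z,11aS)-10-(hydroxymethyl)-6-methyl-3-methylidene-2,7-dioxo-2,3,3a,4,5,6,7,11a-octahydro-6,9-epoxycyclodeca[b]furan-4-yl (2E)-but-2-enoate
Conditions: HF·pyridine, pyridine, THF, 0 °C → rt
Reagents that add atoms: none
Why: Buffered fluoride desilylation cleaves the Si–O bond without adding to the α-methylene lactone or cleaving either ester.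

**Compound list**
1 | D-glutamic acid | N[C@H](CCC(=O)O)C(=O)O | starting material
2 | (2R)-5-oxooxolane-2-carboxylic acid | OC(=O)[C@H]1CCC(=O)O1 | intermediate
3 | (5R)-5-(hydroxymethyl)oxolan-2-one | OC[C@H]1CCC(=O)O1 | intermediate
4 | (2R)-5-oxooxolane-2-carbaldehyde | O=C[C@H]1CCC(=O)O1 | intermediate
5 | (5R)-5-ethenyloxolan-2-one | C=C[C@H]1CCC(=O)O1 | intermediate
6 | lithium (5R)-5-ethenyl-4,5-dihydrofuran-2-olate | C=C[C@H]1CC=C(O[Li])O1 | intermediate
7 | (5R)-5-ethenyl-3-(phenylselanyl)oxolan-2-one (both C3 epimers) | C=C[C@H]1CC([Se]c2ccccc2)C(=O)O1 | intermediate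
8 | lithium (5R)-5-ethenyl-3-(phenylselanyl)-4,5-dihydrofuran-2-olate | C=C[C@H]1CC([Se]c2ccccc2)=C(O[Li])O1 | intermediate
9 | (5R)-5-ethenyl-3-(hydroxymethyl)-3-(phenylselanyl)oxolan-2-one (both C3 epimers) | C=C[C@H]1CC(CO)([Se]c2ccccc2)C(=O)O1 | intermediate
10 | (5R)-5-ethenyl-3-(hydroxymethyl)-3-(phenylseleninyl)oxolan-2-one | C=C[C@H]1CC(CO)([Se](=O)c2ccccc2)C(=O)O1 | intermediate
11 | (5S)-5-ethenyl-3-(hydroxymethyl)furan-2(5H)-one | C=C[C@H]1C=C(CO)C(=O)O1 | intermediate
12 | (5S)-3-(bromomethyl)-5-ethenylfuran-2(5H)-one | C=C[C@H]1C=C(CBr)C(=O)O1 | intermediate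
13 | 2-bromoprop-2-en-1-ol | C=C(Br)CO | starting material
14 | [(2-bromoprop-2-en-1-yl)oxy](tert-butyl)diphenylsilane | C=C(Br)CO[Si](c1ccccc1)(c1ccccc1)C(C)(C)C | intermediate
15 | tert-butyl{[2-methylidene-4-(trimethylsilyl)but-3-yn-1-yl]oxy}diphenylsilane | C=C(C#C[Si](C)(C)C)CO[Si](c1ccccc1)(c1ccccc1)C(C)(C)C | intermediate
16 | tert-butyl[(2-methylidenebut-3-yn-1-yl)oxy]diphenylsilane | C=C(C#C)CO[Si](c1ccccc1)(c1ccccc1)C(C)(C)C | intermediate
17 | (S)-lactic acid | C[C@H](O)C(=O)O | starting material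
18 | (2S,5S)-2-tert-butyl-5-methyl-1,3-dioxolan-4-one | C[C@@H]1O[C@H](C(C)(C)C)OC1=O | intermediate
19 | lithium (2S)-2-tert-butyl-5-methyl-1,3-dioxol-4-olate | CC1=C(O[Li])O[C@@H](C(C)(C)C)O1 | intermediate
20 | (2S,5R)-2-tert-butyl-5-methyl-5-(prop-2-en-1-yl)-1,3-dioxolan-4-one | C=CC[C@@]1(C)O[C@H](C(C)(C)C)OC1=O | intermediate
21 | (2S,5R)-2-tert-butyl-5-methyl-5-(2-oxoethyl)-1,3-dioxolan-4-one | O=CC[C@@]1(C)O[C@H](C(C)(C)C)OC1=O | intermediate
22 | (2S,5R)-2-tert-butyl-5-(2,2-dimethoxyethyl)-5-methyl-1,3-dioxolan-4-one | COC(OC)C[C@@]1(C)O[C@H](C(C)(C)C)OC1=O | intermediate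
23 | (2R)-2-hydroxy-N,4,4-trimethoxy-N,2-dimethylbutanamide | COC(OC)C[C@@](C)(O)C(=O)N(C)OC | intermediate
24 | (2R)-N,4,4-trimethoxy-N,2-dimethyl-2-[(trimethylsilyl)oxy]butanamide | COC(OC)C[C@@](C)(O[Si](C)(C)C)C(=O)N(C)OC | intermediate
25 | lithium 3-{[(tert-butyldiphenylsilyl)oxy]methyl}but-3-en-1-yn-1-ide | [Li]C#CC(=C)CO[Si](c1ccccc1)(c1ccccc1)C(C)(C)C | intermediate
26 | (3R)-8-[(tert-butyldiphenylsilyl)oxy]-1,1-dimethoxy-3-methyl-7-methylidene-3-[(trimethylsilyl)oxy]oct-5-yn-4-one | COC(OC)C[C@@](C)(O[Si](C)(C)C)C(=O)C#CC(=C)CO[Si](c1ccccc1)(c1ccccc1)C(C)(C)C | intermediate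
27 | (3R)-8-[(tert-butyldiphenylsilyl)oxy]-3-hydroxy-1,1-dimethoxy-3-methyl-7-methylideneoct-5-yn-4-one | COC(OC)C[C@@](C)(O)C(=O)C#CC(=C)CO[Si](c1ccccc1)(c1ccccc1)C(C)(C)C | intermediate
28 | (2R)-5-{3-[(tert-butyldiphenylsilyl)oxy]prop-1-en-2-yl}-2-(2,2-dimethoxyethyl)-2-methylfuran-3(2H)-one | COC(OC)C[C@@]1(C)OC(C(=C)CO[Si](c2ccccc2)(c2ccccc2)C(C)(C)C)=CC1=O | intermediate
29 | 2-[(2R)-5-{3-[(tert-butyldiphenylsilyl)oxy]prop-1-en-2-yl}-2-methyl-3-oxo-2,3-dihydrofuran-2-yl]acetaldehyde | O=CC[C@@]1(C)OC(C(=C)CO[Si](c2ccccc2)(c2ccccc2)C(C)(C)C)=CC1=O | intermediate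
30 | bromo{[(5S)-5-ethenyl-2-oxo-2,5-dihydrofuran-3-yl]methyl}zinc | C=C[C@H]1C=C(C[Zn]Br)C(=O)O1 | intermediate
31 | (4S,5S)-4-{(1R)-2-[(2R)-5-{3-[(tert-butyldiphenylsilyl)oxy]prop-1-en-2-yl}-2-methyl-3-oxo-2,3-dihydrofuran-2-yl]-1-hydroxyethyl}-5-ethenyl-3-methylideneoxolan-2-one | C=C1C(=O)O[C@@H](C=C)[C@@H]1[C@H](O)C[C@@]1(C)OC(C(=C)CO[Si](c2ccccc2)(c2ccccc2)C(C)(C)C)=CC1=O | intermediate
32 | (3aS,4R,6R,10Z,11aS)-10-{[(tert-butyldiphenylsilyl)oxy]methyl}-4-hydroxy-6-methyl-3-methylidene-3a,4,5,6-tetrahydro-6,9-epoxycyclodeca[b]furan-2,7(3H,11aH)-dione | C=C1C(=O)O[C@H]2/C=C(/CO[Si](c4ccccc4)(c4ccccc4)C(C)(C)C)C3=CC(=O)[C@@](C)(C[C@@H](O)[C@H]12)O3 | intermediate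
33 | (3aS,4R,6R,10Z,11aS)-10-{[(tert-butyldiphenylsilyl)oxy]methyl}-6-methyl-3-methylidene-2,7-dioxo-2,3,3a,4,5,6,7,11a-octahydro-6,9-epoxycyclodeca[b]furan-4-yl (2E)-but-2-enoate | C=C1C(=O)O[C@H]2/C=C(/CO[Si](c4ccccc4)(c4ccccc4)C(C)(C)C)C3=CC(=O)[C@@](C)(C[C@@H](OC(=O)/C=C/C)[C@H]12)O3 | intermediate
34 | (3aS,4R,6R,10Z,11aS)-10-(hydroxymethyl)-6-methyl-3-methylidene-2,7-dioxo-2,3,3a,4,5,6,7,11a-octahydro-6,9-epoxycyclodeca[b]furan-4-yl (2E)-but-2-enoate (CNP0225232.1) | C=C1C(=O)O[C@H]2/C=C(/CO)C3=CC(=O)[C@@](C)(C[C@@H](OC(=O)/C=C/C)[C@H]12)O3 | target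

**Totals**
Total step count: 23.
Longest linear sequence: 12 steps (steps 12–19 then 20–23 from (S)-lactic acid; the lactone branch, steps 1–8 then 20–23, is equally long).

**Three steps most likely to fail, with fallbacks**

Step 21 (ring-closing metathesis). The ring is bridged and strained, and the catalyst must close onto a 1,1-disubstituted alkene that sits next to a bulky silyl ether. Fallback, hydroxyl-assisted closure on the unprotected substrate: setting out from 31, the silyl ether is removed first (HF·pyridine, pyridine, THF) to give the desilylated diene diol F1. Its free allylic hydroxyl removes the steric shield and speeds ruthenium alkylidene turnover at that alkene. Metathesis with the same ruthenium catalyst (toluene, 1 mM, 80 °C) then gives the macrocyclic diol F2. Selective silylation of the primary allylic alcohol (TBDPSCl, imidazole, CH2Cl2, −20 °C) comes back to the route at 32.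

Step 20 (Barbier allylation). The aldehyde is fragile, and the C8 configuration rests on the chair transition state winning over any bias from the remote C10 centre. Fallback, correction of C8 by inversion instead of by the allylation itself: setting out from 12 and 29 under the same zinc conditions, if the (1S) carbinol predominates it is isolated as the 8-epi alcohol F3. It is cyclised exactly as in step 21 to the 8-epi macrocyclic alcohol F4. Mitsunobu esterification with (E)-crotonic acid (PPh3, diisopropyl azodicarboxylate, THF, 0 °C) then installs the ester with inversion at C8 and comes back to the route at 33, skipping step 22.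

Step 4 (Wittig methylenation). The α-acyloxy aldehyde can epimerise or oligomerise under the basic ylide, and any loss of configuration here lowers the enantiopurity of everything downstream. Fallback, Peterson olefination with a non-basic elimination: setting out from 4, Me3SiCH2MgCl (Et2O, −78 °C) adds to the aldehyde faster than it deprotonates it or attacks the lactone, giving the β-hydroxysilane F5. Aqueous HF in MeCN then brings about elimination and comes back to the route at 5.

**Further compounds**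
F1 | step 21 | (4S,5S)-5-ethenyl-4-{(1R)-1-hydroxy-2-[(2R)-5-(3-hydroxyprop-1-en-2-yl)-2-methyl-3-oxo-2,3-dihydrofuran-2-yl]ethyl}-3-methylideneoxolan-2-one | C=C1C(=O)O[C@@H](C=C)[C@@H]1[C@H](O)C[C@@]1(C)OC(C(=C)CO)=CC1=O
F2 | step 21 | (3aS,4R,6R,10Z,11aS)-4-hydroxy-10-(hydroxymethyl)-6-methyl-3-methylidene-3a,4,5,6-tetrahydro-6,9-epoxycyclodeca[b]furan-2,7(3H,11aH)-dione | C=C1C(=O)O[C@H]2/C=C(/CO)C3=CC(=O)[C@@](C)(C[C@@H](O)[C@H]12)O3
F3 | step 20 | (4S,5S)-4-{(1S)-2-[(2R)-5-{3-[(tert-butyldiphenylsilyl)oxy]prop-1-en-2-yl}-2-methyl-3-oxo-2,3-dihydrofuran-2-yl]-1-hydroxyethyl}-5-ethenyl-3-methylideneoxolan-2-one | C=C1C(=O)O[C@@H](C=C)[C@@H]1[C@@H](O)C[C@@]1(C)OC(C(=C)CO[Si](c2ccccc2)(c2ccccc2)C(C)(C)C)=CC1=O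
F4 | step 20 | (3aS,4S,6R,10Z,11aS)-10-{[(tert-butyldiphenylsilyl)oxy]methyl}-4-hydroxy-6-methyl-3-methylidene-3a,4,5,6-tetrahydro-6,9-epoxycyclodeca[b]furan-2,7(3H,11aH)-dione | C=C1C(=O)O[C@H]2/C=C(/CO[Si](c4ccccc4)(c4ccccc4)C(C)(C)C)C3=CC(=O)[C@@](C)(C[C@H](O)[C@H]12)O3
F5 | step 4 | (5R)-5-[1-hydroxy-2-(trimethylsilyl)ethyl]oxolan-2-one (both carbinol epimers) | C[Si](C)(C)CC(O)[C@H]1CCC(=O)O1
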